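**Retrosynthetic overview**
- The target is reached by opening an enol lactone; the lactone precursor comes from a new, catalyst-controlled dearomative C-prenylation that creates the quaternary centre.
- The phenol lactone comes from a carbene-catalysed annulation of a 6-alkyl-5,7-dihydroxychromanone with 3-phenylpropynal (C8–C bond, benzylic centre, temporary ring C).
- The cis-2,3-dimethylchromanone (ring B) comes from a Mitsunobu closure, with inversion, of an anti β-hydroxy aryl ketone.
- That ketone comes from phloroglucinol (ring A) by two directed ortho-metalations: cuprate alkylation with the C11 side-chain tosylate, then acylation with a Weinreb amide.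
- Side chain: Evans benzyloxymethylation, then Wittig. Acyl unit: Fráter–Seebach methylation of ethyl (R)-3-hydroxybutanoate. Ring order: A (bought), B, C, dearomatise A, open C.

Assumption: the target is taken as the drawn C4-enol/C5,C7-diketo tautomer, and the sense of induction of the chiral catalysts in steps 16 and 17 is taken by analogy (the antipodal catalyst is used if it proves opposite).

Ring positions in the text use chromanone numbering (O1, C2, C3, C4, C4a, C5 to C8, C8a).

**Step 1**
Reactants: 1 ethyl (R)-3-hydroxybutanoate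
Product: 3 ethyl (2R,3R)-3-hydroxy-2-methylbutanoate, via dilithium alkoxide-enolate 2 (not isolated)
Conditions: LiN(i-Pr)2 (2.2 equiv), THF, −50 to −20 °C; MeI, DMPU, −78 to −20 °C; H2O
Reagents that add atoms: iodomethane (CI)
Why: Fráter–Seebach alkylation, in which the chelated dianion is methylated anti to the C3 substituent, sets C2 as R (anti, dr about 95:5) while C3 comes from the chiral pool.

**Step 2**
Reactants: 3 ethyl (2R,3R)-3-hydroxy-2-methylbutanoate
Product: 4 ethyl (2R,3R)-3-(tert-butyldimethylsilyloxy)-2-methylbutanoate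
Conditions: TBSCl, imidazole, DMF, rt
Reagents that add atoms: tert-butyldimethylsilyl chloride (CC(C)(C)[Si](C)(C)Cl)
Why: Standard silylation of a secondary alcohol (TBS protection) that touches no stereocentre.

**Step 3**
Reactants: 4 ethyl (2R,3R)-3-(tert-butyldimethylsilyloxy)-2-methylbutanoate
Product: 5 (2R,3R)-3-(tert-butyldimethylsilyloxy)-N-methoxy-N,2-dimethylbutanamide
Conditions: MeNH(OMe)·HCl, i-PrMgCl, THF, −20 to 0 °C
Reagents that add atoms: N,O-dimethylhydroxylamine hydrochloride (CNOC.Cl)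
Why: Weinreb amide formation by magnesium-amide aminolysis of the ester is faster than α-deprotonation at −20 °C, so both stereocentres are kept.

**Step 4**
Reactants: 6 5-methylhex-5-enoic acid; 7 (S)-4-benzyloxazolidin-2-one
Product: 9 (S)-4-benzyl-3-(5-methylhex-5-enoyl)oxazolidin-2-one, via mixed pivalic anhydride 8 (not isolated)
Conditions: t-BuCOCl, Et3N, THF, −20 °C; then 7, LiCl, −20 °C to rt
Reagents that add atoms: none
Why: N-acylation of the Evans auxiliary through the mixed anhydride (LiCl-promoted acyl transfer) creates no new stereocentre.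

**Step 5**
Reactants: 9 (S)-4-benzyl-3-(5-methylhex-5-enoyl)oxazolidin-2-one
Product: 11 (S)-4-benzyl-3-[(R)-2-(benzyloxymethyl)-5-methylhex-5-enoyl]oxazolidin-2-one, via trichlorotitanium (Z)-enolate 10 (not isolated)
Conditions: TiCl4, i-Pr2NEt, CH2Cl2, 0 °C; BnOCH2Cl (1.2 equiv), 0 °C, 1 h
Reagents that add atoms: benzyl chloromethyl ether (ClCOCc1ccccc1)
Why: Evans asymmetric alkylation, in which the chelated (Z)-enolate is attacked on the face opposite the auxiliary benzyl group, sets the new centre as R (dr above 95:5); the isopropenyl group is far less nucleophilic than the enolate.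

**Step 6**
Reactants: 11 (S)-4-benzyl-3-[(R)-2-(benzyloxymethyl)-5-methylhex-5-enoyl]oxazolidin-2-one
Product: 12 (S)-2-(benzyloxymethyl)-5-methylhex-5-en-1-ol
Conditions: LiBH4, H2O (1 equiv), Et2O, 0 °C
Reagents that add atoms: none
Why: Reductive removal of the auxiliary (hydride attack at the exocyclic imide carbonyl) leaves the α-centre untouched; the descriptor becomes S only through the priority rules.

**Step 7**
Reactants: 12 (S)-2-(benzyloxymethyl)-5-methylhex-5-en-1-ol
Product: 13 (R)-2-(benzyloxymethyl)-5-methylhex-5-enal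
Conditions: Dess–Martin periodinane, CH2Cl2, 0 °C to rt
Reagents that add atoms: none
Why: Dess–Martin oxidation under non-basic conditions gives the α-branched aldehyde without epimerisation or β-elimination of the benzyloxy group.

**Step 8**
Reactants: 13 (R)-2-(benzyloxymethyl)-5-methylhex-5-enal
Product: 14 benzyl (S)-5-methyl-2-(2-methylprop-1-enyl)hex-5-enyl ether
Conditions: i-PrPPh3I, n-BuLi, THF, 0 °C; then 13, −78 to 0 °C
Reagents that add atoms: isopropyltriphenylphosphonium iodide (CC(C)[P+](c1ccccc1)(c1ccccc1)c1ccccc1.[I-])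
Why: Wittig olefination with the non-stabilised isopropylidene ylide installs the 2-methylprop-1-enyl group at low temperature, fast enough to keep the α-centre intact.

**Step 9**
Reactants: 14 benzyl (S)-5-methyl-2-(2-methylprop-1-enyl)hex-5-enyl ether
Product: 15 (S)-5-methyl-2-(2-methylprop-1-enyl)hex-5-en-1-ol
Conditions: lithium 4,4'-di-tert-butylbiphenylide, THF, −78 °C; H2O
Reagents that add atoms: none
Why: Reductive cleavage of the benzyl ether by an arene radical anion spares the isolated alkenes, and the ether oxygen is homoallylic and not allylic.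

**Step 10**
Reactants: 15 (S)-5-methyl-2-(2-methylprop-1-enyl)hex-5-en-1-ol
Product: 16 (S)-5-methyl-2-(2-methylprop-1-enyl)hex-5-enyl 4-methylbenzenesulfonate
Conditions: TsCl, Et3N, DMAP (cat.), CH2Cl2, 0 °C
Reagents that add atoms: p-toluenesulfonyl chloride (Cc1ccc(cc1)S(=O)(=O)Cl)
Why: Tosylation of the primary alcohol; a tosylate is chosen over a triflate because this homoallylic system would ionise with alkene participation.

**Step 11**
Reactants: 17 phloroglucinol
Product: 18 1,3,5-tris(methoxymethoxy)benzene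
Conditions: MOMCl (3.6 equiv), i-Pr2NEt, DMF, 0 °C to rt
Reagents that add atoms: chloromethyl methyl ether (COCCl)
Why: Exhaustive O-alkylation gives three MOM acetals, which protect the phenols and later act as ortho-directing groups.

**Step 12**
Reactants: 18 1,3,5-tris(methoxymethoxy)benzene (2 equiv); 16 (S)-5-methyl-2-(2-methylprop-1-enyl)hex-5-enyl 4-methylbenzenesulfonate
Product: 21 2-[(R)-5-methyl-2-(2-methylprop-1-enyl)hex-5-enyl]-1,3,5-tris(methoxymethoxy)benzene, via aryllithium 19 (not isolated), via lithium diarylcuprate 20 (not isolated)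
Conditions: n-BuLi, THF, 0 °C; CuI (0.5 equiv), −40 °C; then 16, Et2O–THF, −40 °C to rt; aq. NH4Cl
Reagents that add atoms: none
Why: Directed ortho-metalation between two MOM ethers, transmetalation to the Gilman cuprate and SN2 displacement of the primary tosylate (cuprate alkylation) attach the side chain; its stereocentre is β to the reacting carbon and is unaffected.

**Step 13**
Reactants: 21 2-[(R)-5-methyl-2-(2-methylprop-1-enyl)hex-5-enyl]-1,3,5-tris(methoxymethoxy)benzene; 5 (2R,3R)-3-(tert-butyldimethylsilyloxy)-N-methoxy-N,2-dimethylbutanamide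
Product: 23 (2R,3R)-3-(tert-butyldimethylsilyloxy)-2-methyl-1-{2,4,6-tris(methoxymethoxy)-3-[(R)-5-methyl-2-(2-methylprop-1-enyl)hex-5-enyl]phenyl}butan-1-one, via aryllithium 22 (not isolated)
Conditions: n-BuLi, TMEDA, THF, 0 °C; then 5, −78 to 0 °C; H2O
Reagents that add atoms: none
Why: A second directed ortho-metalation (the two free ring positions are equivalent, each between two MOM ethers) and Weinreb ketone synthesis give the aryl ketone; the chelated tetrahedral adduct prevents over-addition and enolisation of the α-centre.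

**Step 14**
Reactants: 23 the tris-MOM silyloxy ketone
Product: 24 (2R,3R)-3-hydroxy-2-methyl-1-{2,4,6-trihydroxy-3-[(R)-5-methyl-2-(2-methylprop-1-enyl)hex-5-enyl]phenyl}butan-1-one
Conditions: HCl (cat.), MeOH–THF, 40 °C
Reagents that add atoms: none
Why: Acid-catalysed methanolysis removes the three acetals and the silyl ether; the side-chain alkenes cannot give five- or six-membered cyclic ethers by Markovnikov addition of a phenol, and the prenyl group is not yet present.

**Step 15**
Reactants: 24 the trihydroxyphenyl β-hydroxy ketone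
Product: 25 (2S,3R)-5,7-dihydroxy-2,3-dimethyl-6-[(R)-5-methyl-2-(2-methylprop-1-enyl)hex-5-enyl]chroman-4-one
Conditions: PPh3, DIAD, THF (0.01 M), 0 °C to rt
Reagents that add atoms: none
Why: Intramolecular Mitsunobu etherification displaces the activated secondary alcohol with inversion (3R of the chain becomes 2S of the chromanone), turning the anti pattern into the cis-2,3-dimethylchromanone; closure goes through the unhindered ortho hydroxyl next to the ring C–H because the carbonyl is chelated by the hydroxyl buttressed by the side chain.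

**Step 16**
Reactants: 25 the 6-alkyl-5,7-dihydroxychromanone; 26 3-phenylprop-2-ynal
Product: 27 (2S,3R,10R)-5-hydroxy-2,3-dimethyl-6-[(R)-5-methyl-2-(2-methylprop-1-enyl)hex-5-enyl]-10-phenyl-2,3,9,10-tetrahydro-4H,8H-pyrano[2,3-f]chromene-4,8-dione (25 with C8 and O7 bridged by CH(Ph)–CH2–C(=O))
Conditions: Bode-type chiral N-mesityl aminoindanol triazolium chloride (10 mol %), toluene, 40 °C, no added base
Reagents that add atoms: none
Why: Carbene-catalysed redox annulation of an ynal with a phenol (Coates–Claisen type): the catalyst-bound α,β-unsaturated acyl azolium from 26 is attacked by the C7 hydroxyl, a [3,3] shift forms the C8–C bond at the only free ortho carbon and the same oxygen closes the lactone, the chiral backbone setting the benzylic centre as R.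

**Step 17**
Reactants: 27 the phenol lactone
Product: 28 (2S,3R,6S,10R)-2,3-dimethyl-6-(3-methylbut-2-enyl)-6-[(R)-5-methyl-2-(2-methylprop-1-enyl)hex-5-enyl]-10-phenyl-2,3,9,10-tetrahydro-4H,8H-pyrano[2,3-f]chromene-4,5,8(6H)-trione
Conditions: prenyl acetate (1.5 equiv), Pd2(dba)3·CHCl3 (2.5 mol %), (R,R)-DACH-phenyl Trost ligand (7.5 mol %), Cs2CO3 (1.2 equiv), THF, 0 °C to rt
Reagents that add atoms: 3-methylbut-2-enyl acetate (CC(=O)OCC=C(C)C)
Why: Proposed new method: a ligand-controlled, face-selective dearomative C-prenylation of a hexasubstituted acylphloroglucinol-type phenol, in which zerovalent palladium ionises prenyl acetate to a π-prenyl complex, the caesium C5 phenoxide (chelated to the C4 carbonyl) is held by hydrogen bonds to the amide N–H groups of the ligand, and outer-sphere attack of C6 (ortho to the phenoxide, the only nucleophilic ring carbon not tied into a ring) on the unsubstituted allyl terminus gives the linear prenyl group and the 6S quaternary centre from the face set by the chiral pocket, O-prenylation being reversible under the catalyst; the closest known reaction types are the palladium-catalysed asymmetric allylic dearomatisation of naphthols and the non-selective alkylative dearomatisation of acylphloroglucinols.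

**Step 18**
Reactants: 28 the dearomatised enol lactone
Product: 29 (3R)-3-[(2S,3R,6S)-4-hydroxy-2,3-dimethyl-6-(3-methylbut-2-enyl)-6-[(R)-5-methyl-2-(2-methylprop-1-enyl)hex-5-enyl]-5,7-dioxo-3,5,6,7-tetrahydro-2H-chromen-8-yl]-3-phenylpropanoic acid (CNP0155375.3)
Conditions: LiOH, THF–H2O, 0 °C; then 1 M HCl to pH 3
Reagents that add atoms: water (O)
Why: Saponification of the activated enol lactone at 0 °C gives the stabilised triketone anion, which protects the cis-dimethylchromanone from epimerisation, and acidification gives the enolised target.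

**Compound list**
1 | ethyl (R)-3-hydroxybutanoate | CCOC(=O)C[C@@H](C)O | starting material
2 | dilithium alkoxide-enolate of 1 | [Li+].[Li+].CCOC([O-])=C[C@@H](C)[O-] | intermediate
3 | ethyl (2R,3R)-3-hydroxy-2-methylbutanoate | CCOC(=O)[C@H](C)[C@@H](C)O | intermediate
4 | ethyl (2R,3R)-3-(tert-butyldimethylsilyloxy)-2-methylbutanoate | CCOC(=O)[C@H](C)[C@@H](C)O[Si](C)(C)C(C)(C)C | intermediate
5 | (2R,3R)-3-(tert-butyldimethylsilyloxy)-N-methoxy-N,2-dimethylbutanamide | CON(C)C(=O)[C@H](C)[C@@H](C)O[Si](C)(C)C(C)(C)C | intermediate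
6 | 5-methylhex-5-enoic acid | C=C(C)CCCC(=O)O | starting material
7 | (S)-4-benzyloxazolidin-2-one | O=C1OC[C@H](Cc2ccccc2)N1 | starting material
8 | 5-methylhex-5-enoic pivalic anhydride | C=C(C)CCCC(=O)OC(=O)C(C)(C)C | intermediate
9 | (S)-4-benzyl-3-(5-methylhex-5-enoyl)oxazolidin-2-one | C=C(C)CCCC(=O)N1C(=O)OC[C@@H]1Cc1ccccc1 | intermediate
10 | trichlorotitanium (Z)-enolate of 9 | C=C(C)CC/C=C(\O[Ti](Cl)(Cl)Cl)N1C(=O)OC[C@@H]1Cc1ccccc1 | intermediate
11 | (S)-4-benzyl-3-[(R)-2-(benzyloxymethyl)-5-methylhex-5-enoyl]oxazolidin-2-one | C=C(C)CC[C@@H](C(=O)N1C(=O)OC[C@@H]1Cc1ccccc1)COCc1ccccc1 | intermediate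
12 | (S)-2-(benzyloxymethyl)-5-methylhex-5-en-1-ol | C=C(C)CC[C@@H](CO)COCc1ccccc1 | intermediate
13 | (R)-2-(benzyloxymethyl)-5-methylhex-5-enal | C=C(C)CC[C@@H](C=O)COCc1ccccc1 | intermediate
14 | benzyl (S)-5-methyl-2-(2-methylprop-1-enyl)hex-5-enyl ether | C=C(C)CC[C@@H](C=C(C)C)COCc1ccccc1 | intermediate
15 | (S)-5-methyl-2-(2-methylprop-1-enyl)hex-5-en-1-ol | C=C(C)CC[C@@H](C=C(C)C)CO | intermediate
16 | (S)-5-methyl-2-(2-methylprop-1-enyl)hex-5-enyl 4-methylbenzenesulfonate | C=C(C)CC[C@@H](C=C(C)C)COS(=O)(=O)c1ccc(C)cc1 | intermediate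
17 | phloroglucinol (benzene-1,3,5-triol) | Oc1cc(O)cc(O)c1 | starting material
18 | 1,3,5-tris(methoxymethoxy)benzene | COCOc1cc(OCOC)cc(OCOC)c1 | intermediate
19 | 2,4,6-tris(methoxymethoxy)phenyllithium | [Li]c1c(OCOC)cc(OCOC)cc1OCOC | intermediate
20 | lithium bis[2,4,6-tris(methoxymethoxy)phenyl]cuprate | [Li+].COCOc1cc(OCOC)cc(OCOC)c1[Cu-]c1c(OCOC)cc(OCOC)cc1OCOC | intermediate
21 | 2-[(R)-5-methyl-2-(2-methylprop-1-enyl)hex-5-enyl]-1,3,5-tris(methoxymethoxy)benzene | C=C(C)CC[C@@H](C=C(C)C)Cc1c(OCOC)cc(OCOC)cc1OCOC | intermediate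
22 | 2,4,6-tris(methoxymethoxy)-3-[(R)-5-methyl-2-(2-methylprop-1-enyl)hex-5-enyl]phenyllithium | C=C(C)CC[C@@H](C=C(C)C)Cc1c(OCOC)cc(OCOC)c([Li])c1OCOC | intermediate
23 | (2R,3R)-3-(tert-butyldimethylsilyloxy)-2-methyl-1-{2,4,6-tris(methoxymethoxy)-3-[(R)-5-methyl-2-(2-methylprop-1-enyl)hex-5-enyl]phenyl}butan-1-one | C=C(C)CC[C@@H](C=C(C)C)Cc1c(OCOC)cc(OCOC)c(C(=O)[C@H](C)[C@@H](C)O[Si](C)(C)C(C)(C)C)c1OCOC | intermediate
24 | (2R,3R)-3-hydroxy-2-methyl-1-{2,4,6-trihydroxy-3-[(R)-5-methyl-2-(2-methylprop-1-enyl)hex-5-enyl]phenyl}butan-1-one | C=C(C)CC[C@@H](C=C(C)C)Cc1c(O)cc(O)c(C(=O)[C@H](C)[C@@H](C)O)c1O | intermediate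
25 | (2S,3R)-5,7-dihydroxy-2,3-dimethyl-6-[(R)-5-methyl-2-(2-methylprop-1-enyl)hex-5-enyl]chroman-4-one | C=C(C)CC[C@@H](C=C(C)C)Cc1c(O)cc2c(c1O)C(=O)[C@H](C)[C@H](C)O2 | intermediate
26 | 3-phenylprop-2-ynal | O=CC#Cc1ccccc1 | starting material
27 | (2S,3R,10R)-5-hydroxy-2,3-dimethyl-6-[(R)-5-methyl-2-(2-methylprop-1-enyl)hex-5-enyl]-10-phenyl-2,3,9,10-tetrahydro-4H,8H-pyrano[2,3-f]chromene-4,8-dione | C=C(C)CC[C@@H](C=C(C)C)Cc1c(O)c2c(c3c1OC(=O)C[C@@H]3c1ccccc1)O[C@@H](C)[C@@H](C)C2=O | intermediate
28 | (2S,3R,6S,10R)-2,3-dimethyl-6-(3-methylbut-2-enyl)-6-[(R)-5-methyl-2-(2-methylprop-1-enyl)hex-5-enyl]-10-phenyl-2,3,9,10-tetrahydro-4H,8H-pyrano[2,3-f]chromene-4,5,8(6H)-trione | C=C(C)CC[C@@H](C=C(C)C)C[C@@]1(CC=C(C)C)C(=O)C2=C(O[C@@H](C)[C@@H](C)C2=O)C2=C1OC(=O)C[C@@H]2c1ccccc1 | intermediate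
29 | (3R)-3-[(2S,3R,6S)-4-hydroxy-2,3-dimethyl-6-(3-methylbut-2-enyl)-6-[(R)-5-methyl-2-(2-methylprop-1-enyl)hex-5-enyl]-5,7-dioxo-3,5,6,7-tetrahydro-2H-chromen-8-yl]-3-phenylpropanoic acid | C=C(C)CC[C@@H](C=C(C)C)C[C@@]1(CC=C(C)C)C(=O)C2=C(O)[C@H](C)[C@H](C)OC2=C([C@H](CC(=O)O)c2ccccc2)C1=O | target

**Totals**
Total step count: 18.
Longest linear sequence: 14 steps (steps 4 to 10, then steps 12 to 18).

**Three steps most likely to fail**

Step 17 (the proposed new step). Risks are low facial selectivity at C6, stalling at the O-prenyl ether, or attack at C8. The fallback uses known chemistry, sets out from 27 and comes back to the route at 29. LiOH in THF–water opens the lactone to (3R)-3-[(2S,3R)-5,7-dihydroxy-2,3-dimethyl-4-oxo-6-[(R)-5-methyl-2-(2-methylprop-1-enyl)hex-5-enyl]chroman-8-yl]-3-phenylpropanoic acid F1. Classical alkylative dearomatisation of its polyanion with prenyl bromide in aqueous KOH at 0 °C then prenylates C6 without facial control. This gives 29 together with the C6 epimer of 29 F2, which is removed by reversed-phase preparative HPLC; step 18 is then not needed.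

Step 16. Risks are poor turnover with the chelated phloroglucinol-type phenol, a dead-end aryl ester, or low diastereoselectivity. The fallback sets out from 25 and comes back at 27.
- DCC-mediated esterification of the C7 hydroxyl with propiolic acid gives (2S,3R)-5-hydroxy-2,3-dimethyl-6-[(R)-5-methyl-2-(2-methylprop-1-enyl)hex-5-enyl]-4-oxochroman-7-yl propiolate F3.
- Intramolecular 6-endo hydroarylation at C8 with a monovalent gold catalyst (AuCl(PPh3)/AgOSO2CF3) gives the coumarin (2S,3R)-5-hydroxy-2,3-dimethyl-6-[(R)-5-methyl-2-(2-methylprop-1-enyl)hex-5-enyl]-2,3-dihydro-4H,8H-pyrano[2,3-f]chromene-4,8-dione F4.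
- Asymmetric 1,4-addition of PhB(OH)2 with Rh(acac)(C2H4)2 and (R)-SEGPHOS in dioxane–water at 60 °C sets the benzylic centre and returns 27.

Step 15. Risks are E1cB dehydration of the β-hydroxy ketone and competing closure through the hindered hydroxyl. The fallback sets out from 23 and comes back at 25.
- DBU in toluene deliberately expels the silanolate to give (E)-2-methyl-1-{2,4,6-tris(methoxymethoxy)-3-[(R)-5-methyl-2-(2-methylprop-1-enyl)hex-5-enyl]phenyl}but-2-en-1-one F5.
- HCl in methanol removes the acetals to give (E)-2-methyl-1-{2,4,6-trihydroxy-3-[(R)-5-methyl-2-(2-methylprop-1-enyl)hex-5-enyl]phenyl}but-2-en-1-one F6.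
- The cinchona-alkaloid (quinidine) catalysed intramolecular oxa-Michael addition known for o-tigloylphenols closes the ring cis-selectively to 25; any 8-alkyl regioisomer is removed by chromatography.

**Further compounds**
F1 | step 17 | (3R)-3-[(2S,3R)-5,7-dihydroxy-2,3-dimethyl-4-oxo-6-[(R)-5-methyl-2-(2-methylprop-1-enyl)hex-5-enyl]chroman-8-yl]-3-phenylpropanoic acid | C=C(C)CC[C@@H](C=C(C)C)Cc1c(O)c2c(c(c1O)[C@H](CC(=O)O)c1ccccc1)O[C@@H](C)[C@@H](C)C2=O
F2 | step 17 | C6 epimer of 29 (6R) | C=C(C)CC[C@@H](C=C(C)C)C[C@]1(CC=C(C)C)C(=O)C2=C(O)[C@H](C)[C@H](C)OC2=C([C@H](CC(=O)O)c2ccccc2)C1=O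
F3 | step 16 | (2S,3R)-5-hydroxy-2,3-dimethyl-6-[(R)-5-methyl-2-(2-methylprop-1-enyl)hex-5-enyl]-4-oxochroman-7-yl propiolate | C=C(C)CC[C@@H](C=C(C)C)Cc1c(OC(=O)C#C)cc2c(c1O)C(=O)[C@H](C)[C@H](C)O2
F4 | step 16 | (2S,3R)-5-hydroxy-2,3-dimethyl-6-[(R)-5-methyl-2-(2-methylprop-1-enyl)hex-5-enyl]-2,3-dihydro-4H,8H-pyrano[2,3-f]chromene-4,8-dione | C=C(C)CC[C@@H](C=C(C)C)Cc1c(O)c2c(c3c1OC(=O)C=C3)O[C@@H](C)[C@@H](C)C2=O
F5 | step 15 | (E)-2-methyl-1-{2,4,6-tris(methoxymethoxy)-3-[(R)-5-methyl-2-(2-methylprop-1-enyl)hex-5-enyl]phenyl}but-2-en-1-one | C=C(C)CC[C@@H](C=C(C)C)Cc1c(OCOC)cc(OCOC)c(C(=O)/C(C)=C/C)c1OCOC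
F6 | step 15 | (E)-2-methyl-1-{2,4,6-trihydroxy-3-[(R)-5-methyl-2-(2-methylprop-1-enyl)hex-5-enyl]phenyl}but-2-en-1-one | C=C(C)CC[C@@H](C=C(C)C)Cc1c(O)cc(O)c(C(=O)/C(C)=C/C)c1O
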